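**Plan**

- Retrosynthesis: remove the eight O-benzyl groups; cut both aryl bonds of upper C4 (C4–C8 to the lower catechin and C4–C4a of the upper pyran ring) back to one aldehyde carbon; cut the O1–C8a aryl ether; cut C2–C3 (aldol).
- Forward: a glycolate aldol joins the B-ring aldehyde to C3/C4; the phloroglucinol A ring is attached through O1 by Cu-catalysed O-arylation; C4 is raised to the aldehyde; one acid-triggered operation closes the upper pyran ring (the last ring) and joins C4 to C8 of tetra-O-benzyl-(+)-catechin; hydrogenolysis finishes.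
- Enabling feature: upper C4 is a methine flanked by two phloroglucinol-type carbons (C4a of upper ring A and C8 of lower ring A, each ortho/para to three oxygens), so C4 at the aldehyde level can accept both arenes in turn. The 3,5-dioxygenated phenoxy ring has two equivalent ortho carbons, so the closure has one outcome.
- Stereochemistry: upper C2/C3 (2,3-cis) from an Evans syn aldol under (S)-auxiliary control, carried on with retention; upper C4 (3,4-trans) from attack anti to O-3 on the cyclic C4 cation; lower C2/C3 from (+)-catechin.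

Key step: step 10

Remark: the SMILES is read as an upper (2R,3R,4R) 2,3-cis-3,4-trans unit with a 4-hydroxyphenyl B ring, joined 4→8 to a (2R,3S) catechin unit; 5-iodoresorcinol is taken as commercially available.

**Route**

Step 1
Reactants: 1 (S)-4-benzyloxazolidin-2-one; 2 2-(benzyloxy)acetyl chloride
Product: 3 (S)-4-benzyl-3-[2-(benzyloxy)acetyl]oxazolidin-2-one
Conditions: n-BuLi, THF, −78 °C; then 2, −78 → 0 °C
Reagents that add atoms: none
Why: N-acylation of the lithiated oxazolidinone with an acid chloride is the standard way to attach the auxiliary and creates no stereocentre.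

Step 2
Reactants: 3 (S)-4-benzyl-3-[2-(benzyloxy)acetyl]oxazolidin-2-one; 4 4-(benzyloxy)benzaldehyde
Product: 6 (S)-4-benzyl-3-[(2S,3R)-2-(benzyloxy)-3-[4-(benzyloxy)phenyl]-3-hydroxypropanoyl]oxazolidin-2-one, via dibutylboron Z-enolate 5 (not isolated)
Conditions: Bu2BOTf, Et3N, CH2Cl2, −78 → 0 °C; 4, −78 → 0 °C; pH 7 buffer, MeOH, H2O2, 0 °C
Reagents that add atoms: none
Why: Evans syn-aldol reaction, in which the Z-boron enolate reacts through a chair Zimmerman–Traxler transition state on the face opposite the benzyl group of the (S)-auxiliary, should set the syn (2S,3R) pair that becomes C3 and C2 of the upper unit.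

Step 3
Reactants: 6 aldol adduct
Product: 7 (1R,2R)-2-(benzyloxy)-1-[4-(benzyloxy)phenyl]propane-1,3-diol
Conditions: LiBH4, MeOH (1 equiv), THF, 0 °C
Reagents that add atoms: none
Why: Reductive cleavage of the N-acyl oxazolidinone gives the primary alcohol without touching either stereocentre and removes the carbonyl that would allow retro-aldol cleavage in the basic etherification of step 6.

Step 4
Reactants: 7 diol
Product: 8 (1R,2R)-2-(benzyloxy)-1-[4-(benzyloxy)phenyl]-3-(trityloxy)propan-1-ol
Conditions: TrCl, Et3N, DMAP (cat.), CH2Cl2, rt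
Reagents that add atoms: trityl chloride, ClC(c1ccccc1)(c1ccccc1)c1ccccc1
Why: Tritylation is selective for the primary hydroxyl on steric grounds and gives a base-stable ether that, unlike a silyl or acyl group, cannot migrate to the neighbouring oxygen during step 6.

Step 5
Reactants: 9 5-iodobenzene-1,3-diol
Product: 10 1,3-bis(benzyloxy)-5-iodobenzene
Conditions: BnBr, K2CO3, DMF, rt
Reagents that add atoms: benzyl bromide, BrCc1ccccc1
Why: Williamson ether synthesis on a symmetric diphenol poses no selectivity question.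

Step 6
Reactants: 8 trityl-protected alcohol; 10 1,3-bis(benzyloxy)-5-iodobenzene
Product: 11 (2R,3R)-2-(benzyloxy)-3-[3,5-bis(benzyloxy)phenoxy]-3-[4-(benzyloxy)phenyl]propyl trityl ether
Conditions: CuI (10 mol %), 3,4,7,8-tetramethyl-1,10-phenanthroline (20 mol %), Cs2CO3, toluene, 110 °C, 10 in excess
Reagents that add atoms: none
Why: Ullmann-type copper-catalysed C–O coupling of an aliphatic alcohol with an aryl iodide forms the O–C(aryl) bond without breaking the carbinol C–O bond, so the benzylic configuration from step 2 is retained, and the symmetric iodide can give only one regioisomer.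

Step 7
Reactants: 11 trityl ether
Product: 12 (2R,3R)-2-(benzyloxy)-3-[3,5-bis(benzyloxy)phenoxy]-3-[4-(benzyloxy)phenyl]propan-1-ol
Conditions: CSA (0.1 equiv), MeOH/CH2Cl2 1:1, 0 °C → rt
Reagents that add atoms: none
Why: Acid-catalysed methanolysis of a trityl ether runs through the trityl cation under conditions expected to be too mild to ionise the benzylic aryl ether or the benzyl ethers.

Step 8
Reactants: 12 primary alcohol
Product: 13 (2S,3R)-2-(benzyloxy)-3-[3,5-bis(benzyloxy)phenoxy]-3-[4-(benzyloxy)phenyl]propanal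
Conditions: Dess–Martin periodinane, CH2Cl2, 0 °C → rt; used without chromatography
Reagents that add atoms: none
Why: Dess–Martin oxidation is non-basic, which should avoid both epimerisation of the α-benzyloxy aldehyde and β-elimination of the aryloxide.

Step 9
Reactants: 14 (+)-catechin
Product: 15 5,7,3',4'-tetra-O-benzyl-(+)-catechin
Conditions: BnBr (4.4 equiv), K2CO3, DMF, −10 °C → rt
Reagents that add atoms: benzyl bromide, BrCc1ccccc1
Why: Williamson benzylation with a carbonate base alkylates the four phenols and leaves the aliphatic 3-OH free, with the two stereocentres of catechin untouched.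

Step 10
Reactants: 13 aldehyde; 15 5,7,3',4'-tetra-O-benzyl-(+)-catechin
Product: 17 3,5,7,4'-tetra-O-benzyl-epiafzelechin-(4β→8)-5,7,3',4'-tetra-O-benzylcatechin, via 4-hydroxyflavan 16 (not isolated)
Conditions: 15 (3.5 equiv), TMSOTf (0.3 equiv), 4 Å MS, CH2Cl2, −78 → −30 °C; then Et3N
Reagents that add atoms: none
Why: Proposed new method: TMSOTf activates the aldehyde of 13, the tethered 3,5-bis(benzyloxy)phenoxy ring attacks it through the carbon ortho to the ether oxygen (Friedel–Crafts hydroxyalkylation, new bond C4–C4a) to give the 4-hydroxyflavan 16, the same acid ionises 16 to the C4 benzylic cation stabilised by the ortho and para oxygens of the new A ring, and C8 of 15 captures this cation (Friedel–Crafts alkylation, new bond C4–C8). The closest known reaction types are the acid-induced cyclisation of 3-aryloxypropanals and their acetals to 4-oxygenated chromans and the Lewis-acid coupling of 4-oxygenated flavan-3-ol electrophiles with flavan-3-ol nucleophiles; their union in one flask on an acyclic aldehyde is the new element. The only ring closed is the upper pyran ring, by 6-exo-trig attack of the arene on the carbonyl carbon, and C2 and C3 pass unchanged from 13. The new stereocentre C4 is controlled by the half-chair cation, in which the 2-aryl group is pseudo-equatorial and the cis 3-benzyloxy group pseudo-axial, so 15 should add to the face anti to O-3 and give the 3,4-trans (4β, 4R) product. The step needs one mode of ring closure, secured by the twofold symmetry of the phenoxy ring (two equivalent ortho carbons, para carbon out of reach); attack of 15 at C8 and not C6, expected from the usual preference of 5,7-di-O-benzyl flavan-3-ols; and suppression of further condensation of the product, served by the excess of 15. Should 15 add to the aldehyde first, the resulting cation, then stabilised by the lower A ring, would be closed by the same tethered ring, so both orders of events converge on 17.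

Step 11
Reactants: 17 octa-O-benzyl dimer
Product: 18 Gambiriin C as drawn, (2R,3R,4R)-2-(4-hydroxyphenyl)-4-[(2R,3S)-2-(3,4-dihydroxyphenyl)-3,5,7-trihydroxychroman-8-yl]chroman-3,5,7-triol
Conditions: H2 (1 atm), Pd(OH)2/C, THF/MeOH/H2O, rt; filtration and lyophilisation under inert gas
Reagents that add atoms: none
Why: Hydrogenolysis of benzyl ethers over Pd(OH)2/C is the standard last step for benzylated proanthocyanidins and should leave the interflavan bond, the pyran C–O bonds and all five stereocentres intact.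

**Compound list**

1 | (S)-4-benzyloxazolidin-2-one | O=C1OC[C@H](Cc2ccccc2)N1 | starting material
2 | 2-(benzyloxy)acetyl chloride | O=C(Cl)COCc1ccccc1 | starting material
3 | (S)-4-benzyl-3-[2-(benzyloxy)acetyl]oxazolidin-2-one | O=C1OC[C@H](Cc2ccccc2)N1C(=O)COCc1ccccc1 | intermediate
4 | 4-(benzyloxy)benzaldehyde | O=Cc1ccc(OCc2ccccc2)cc1 | starting material
5 | dibutylboron (Z)-enolate of 3 | CCCCB(CCCC)O/C(=C\OCc1ccccc1)N1C(=O)OC[C@@H]1Cc1ccccc1 | intermediate (not isolated)
6 | (S)-4-benzyl-3-[(2S,3R)-2-(benzyloxy)-3-[4-(benzyloxy)phenyl]-3-hydroxypropanoyl]oxazolidin-2-one | O=C1OC[C@H](Cc2ccccc2)N1C(=O)[C@@H](OCc1ccccc1)[C@H](O)c1ccc(OCc2ccccc2)cc1 | intermediate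
7 | (1R,2R)-2-(benzyloxy)-1-[4-(benzyloxy)phenyl]propane-1,3-diol | OC[C@@H](OCc1ccccc1)[C@H](O)c1ccc(OCc2ccccc2)cc1 | intermediate
8 | (1R,2R)-2-(benzyloxy)-1-[4-(benzyloxy)phenyl]-3-(trityloxy)propan-1-ol | c1ccccc1C(c1ccccc1)(c1ccccc1)OC[C@@H](OCc1ccccc1)[C@H](O)c1ccc(OCc2ccccc2)cc1 | intermediate
9 | 5-iodobenzene-1,3-diol (5-iodoresorcinol) | Oc1cc(O)cc(I)c1 | starting material
10 | 1,3-bis(benzyloxy)-5-iodobenzene | Ic1cc(OCc2ccccc2)cc(OCc2ccccc2)c1 | intermediate
11 | (2R,3R)-2-(benzyloxy)-3-[3,5-bis(benzyloxy)phenoxy]-3-[4-(benzyloxy)phenyl]propyl trityl ether | c1ccccc1C(c1ccccc1)(c1ccccc1)OC[C@@H](OCc1ccccc1)[C@H](Oc1cc(OCc2ccccc2)cc(OCc2ccccc2)c1)c1ccc(OCc2ccccc2)cc1 | intermediate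
12 | (2R,3R)-2-(benzyloxy)-3-[3,5-bis(benzyloxy)phenoxy]-3-[4-(benzyloxy)phenyl]propan-1-ol | OC[C@@H](OCc1ccccc1)[C@H](Oc1cc(OCc2ccccc2)cc(OCc2ccccc2)c1)c1ccc(OCc2ccccc2)cc1 | intermediate
13 | (2S,3R)-2-(benzyloxy)-3-[3,5-bis(benzyloxy)phenoxy]-3-[4-(benzyloxy)phenyl]propanal | O=C[C@@H](OCc1ccccc1)[C@H](Oc1cc(OCc2ccccc2)cc(OCc2ccccc2)c1)c1ccc(OCc2ccccc2)cc1 | intermediate
14 | (+)-catechin, (2R,3S)-2-(3,4-dihydroxyphenyl)chroman-3,5,7-triol | O[C@H]1Cc2c(O)cc(O)cc2O[C@@H]1c1ccc(O)c(O)c1 | starting material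
15 | 5,7,3',4'-tetra-O-benzyl-(+)-catechin, (2R,3S)-5,7-bis(benzyloxy)-2-[3,4-bis(benzyloxy)phenyl]chroman-3-ol | O[C@H]1Cc2c(OCc3ccccc3)cc(OCc3ccccc3)cc2O[C@@H]1c1ccc(OCc2ccccc2)c(OCc2ccccc2)c1 | intermediate
16 | (2R,3R)-3,5,7-tris(benzyloxy)-2-[4-(benzyloxy)phenyl]chroman-4-ol, both C4 epimers | c5ccccc5COc1ccc([C@H]2Oc3cc(OCc5ccccc5)cc(OCc5ccccc5)c3C(O)[C@H]2OCc5ccccc5)cc1 | intermediate (not isolated)
17 | (2R,3S)-5,7-bis(benzyloxy)-2-[3,4-bis(benzyloxy)phenyl]-8-{(2R,3R,4R)-3,5,7-tris(benzyloxy)-2-[4-(benzyloxy)phenyl]chroman-4-yl}chroman-3-ol | c5ccccc5COc1ccc([C@H]2Oc3cc(OCc5ccccc5)cc(OCc5ccccc5)c3[C@H](c3c(OCc5ccccc5)cc(OCc5ccccc5)c4c3O[C@H](c3ccc(OCc5ccccc5)c(OCc5ccccc5)c3)[C@@H](O)C4)[C@H]2OCc5ccccc5)cc1 | intermediate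
18 | Gambiriin C as drawn, (2R,3R,4R)-2-(4-hydroxyphenyl)-4-[(2R,3S)-2-(3,4-dihydroxyphenyl)-3,5,7-trihydroxychroman-8-yl]chroman-3,5,7-triol | Oc1ccc([C@H]2Oc3cc(O)cc(O)c3[C@H](c3c(O)cc(O)c4c3O[C@H](c3ccc(O)c(O)c3)[C@@H](O)C4)[C@H]2O)cc1 | target

**Summary and risks**

Total step count: 11. Longest linear sequence: 9 steps (1, 2, 3, 4, 6, 7, 8, 10, 11).

Steps most likely to fail:

1. Step 10. The two arylations of the aldehyde carbon may lose their order and give intermolecular oligomers, attack of the nucleophile may split between C8 and C6, or the α-carbon of the aldehyde may epimerise before ring closure. The fallback uses known chemistry, sets out from 15 and 13 and comes back at 17, and makes the C4–C8 bond first and regiospecifically. Bromination of 15 with NBS (CH2Cl2, −78 °C → rt), known to occur at C8, would give 8-bromo-5,7,3',4'-tetra-O-benzylcatechin F1. F1 would be converted to its lithium alkoxide (MeLi, 1 equiv) and then to the C8-lithio species (t-BuLi, THF, −78 °C) and added to aldehyde 13 to give the benzylic carbinol F2 as a mixture of carbinol epimers. A catalytic acid (TMSOTf, CH2Cl2, −40 °C) would ionise the carbinol, and the tethered 3,5-bis(benzyloxy)phenoxy ring would close the pyran ring by intramolecular Friedel–Crafts alkylation to give 17.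

2. Step 6. The hindered secondary alkoxide may couple too slowly, so that reduction of the aryl iodide or oxidation of the benzylic alcohol takes over. The fallback sets out from 8 and comes back at 11 and forms the ether by inversion instead of retention. Dess–Martin oxidation of 8 would give the ketone (R)-2-(benzyloxy)-1-[4-(benzyloxy)phenyl]-3-(trityloxy)propan-1-one F3. Chelation-controlled reduction (Zn(BH4)2, Et2O, −20 °C) would give the anti alcohol (1S,2R)-2-(benzyloxy)-1-[4-(benzyloxy)phenyl]-3-(trityloxy)propan-1-ol F4. Mitsunobu etherification of F4 with commercial 3,5-bis(benzyloxy)phenol (DIAD, PPh3, toluene, 0 °C) would invert the benzylic carbon and give 11.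

3. Step 8. The aldehyde may epimerise at the α-carbon or lose the aryloxide by β-elimination during oxidation or handling. The fallback sets out from 12 and comes back at 17 and replaces the aldehyde by a thionium ion as the C4 electrophile. Treatment of 12 with PhSSPh and Bu3P (THF, rt) would give the phenyl sulfide F5, and mCPBA (1 equiv, CH2Cl2, −78 °C) would give the sulfoxide F6. A Pummerer reaction (TFAA, then SnCl4, CH2Cl2, −78 °C) would generate the thionium ion, which the tethered phenoxy ring should trap to give the 4-(phenylsulfanyl)flavan F7. Thiophilic activation of F7 with AgBF4 in the presence of excess 15 (THF, 0 °C), a known way to couple 4-thio flavan-3-ols, would give 17.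

Further compounds
F1 | step 10 | (2R,3S)-5,7-bis(benzyloxy)-2-[3,4-bis(benzyloxy)phenyl]-8-bromochroman-3-ol | O[C@H]1Cc2c(OCc3ccccc3)cc(OCc3ccccc3)c(Br)c2O[C@@H]1c1ccc(OCc2ccccc2)c(OCc2ccccc2)c1
F2 | step 10 | (2R,3S)-5,7-bis(benzyloxy)-2-[3,4-bis(benzyloxy)phenyl]-8-[(2R,3R)-2-(benzyloxy)-3-[3,5-bis(benzyloxy)phenoxy]-3-[4-(benzyloxy)phenyl]-1-hydroxypropyl]chroman-3-ol, both carbinol epimers | OC(c1c(OCc5ccccc5)cc(OCc5ccccc5)c2c1O[C@H](c1ccc(OCc5ccccc5)c(OCc5ccccc5)c1)[C@@H](O)C2)[C@@H](OCc1ccccc1)[C@H](Oc1cc(OCc2ccccc2)cc(OCc2ccccc2)c1)c1ccc(OCc2ccccc2)cc1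
F3 | step 6 | (R)-2-(benzyloxy)-1-[4-(benzyloxy)phenyl]-3-(trityloxy)propan-1-one | c1ccccc1C(c1ccccc1)(c1ccccc1)OC[C@@H](OCc1ccccc1)C(=O)c1ccc(OCc2ccccc2)cc1
F4 | step 6 | (1S,2R)-2-(benzyloxy)-1-[4-(benzyloxy)phenyl]-3-(trityloxy)propan-1-ol | c1ccccc1C(c1ccccc1)(c1ccccc1)OC[C@@H](OCc1ccccc1)[C@@H](O)c1ccc(OCc2ccccc2)cc1
F5 | step 8 | (2S,3R)-2-(benzyloxy)-3-[3,5-bis(benzyloxy)phenoxy]-3-[4-(benzyloxy)phenyl]propyl phenyl sulfide | c1ccccc1SC[C@@H](OCc1ccccc1)[C@H](Oc1cc(OCc2ccccc2)cc(OCc2ccccc2)c1)c1ccc(OCc2ccccc2)cc1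
F6 | step 8 | (2S,3R)-2-(benzyloxy)-3-[3,5-bis(benzyloxy)phenoxy]-3-[4-(benzyloxy)phenyl]propyl phenyl sulfoxide, both sulfur epimers | O=S(c1ccccc1)C[C@@H](OCc1ccccc1)[C@H](Oc1cc(OCc2ccccc2)cc(OCc2ccccc2)c1)c1ccc(OCc2ccccc2)cc1
F7 | step 8 | (2R,3S)-3,5,7-tris(benzyloxy)-2-[4-(benzyloxy)phenyl]-4-(phenylsulfanyl)chromane, both C4 epimers | c5ccccc5COc1ccc([C@H]2Oc3cc(OCc5ccccc5)cc(OCc5ccccc5)c3C(Sc5ccccc5)[C@H]2OCc5ccccc5)cc1
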